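Slowness is what we measure first: in this flask substrate and target both disappear slowly, and we count how many turnovers of the one fit into one of the other.

| flask | substrate | first nucleophile | second nucleophile | remark | time |
|---|---|---|---|---|---|
| birch | 10 mM | 0.50 equiv | 1.1 equiv | run made earlier |  |
| larch | 15 mM | 0.50 equiv | 1.1 equiv | run made earlier |  |
| alder | 20 mM | 0.50 equiv | 0.55 equiv | run made earlier |  |
| flask | 20 mM | 0.500 equiv | 1.10 equiv |  | 15 d |

- a species is counted by the substrate in it: one idle adduct or side product counts as two
- amounts and yields of target count idle adduct too
- steps under discussion: substrate -> intermediate; first nucleophile + intermediate -> target; second nucleophile + intermediate -> other capture product; intermediate -> solvolysis product; substrate + target <-> idle adduct; substrate + target -> side product; second nucleophile + target -> over-reaction product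
- in an amount of target, one idle adduct counts as one target

* time up to 15 d at which target stands highest
* the amount of target, in percent of the substrate charged, at that time
* earliest time at which at least nineteen twentieths of that best amount are there, in d
* latest time at which they still are, in d

| run | time / d | target / % | substrate / % |
|---|---|---|---|
| birch | 0.208 | 11.7 | 42.0 |
| birch | 0.500 | 17.0 | 15.2 |
| birch | 1.25 | 18.9 | 3.1 |
| birch | 3.00 | 14.6 | 0.8 |
| birch | 8.00 | 6.9 | 0 |
| birch | 20.0 | 0.7 | 0 |
| larch | 0.208 | 13.1 | 40.6 |
| larch | 0.500 | 19.2 | 13.7 |
| larch | 1.25 | 20.4 | 3.4 |
| larch | 3.00 | 14.2 | 0.6 |
| larch | 8.00 | 4.3 | 0.2 |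
| larch | 20.0 | 0 | 0 |
| alder | 0.208 | 17.2 | 37.8 |
| alder | 0.625 | 26.8 | 8.7 |
| alder | 2.08 | 27.8 | 1.6 |
| alder | 6.00 | 22.1 | 0.1 |
| alder | 20.0 | 14.5 | 0 |

(readings scatter by 0.3 percentage points)

We read the substrate column of the alder table first. It falls from 37.8% at 0.208 d to 8.7% at 0.625 d, a first-order constant of 3.52 /d at the flask's 20 mM.

Next come the late target rows, from 3.00 d to 8.00 d. Birch loses target at 0.150 /d and larch at 0.239 /d, a ratio of 1.59 against 1.50 in charge at equal equivalents. Alder, with half the equivalents of second nucleophile, loses target at 0.0301 /d between 6.00 d and 20.0 d, more slowly than birch, so we scale at fixed equivalents.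

Birch and alder charge the same c(second nucleophile), 1.1 equiv on 10 mM and 0.55 equiv on 20 mM, yet alder's constant is lower, so the loss does not follow that charge across recipes. We therefore hold the equivalents at those of birch and larch, which are the flask's, and use one pseudo-first-order constant as a working figure for the late rows. Scaling larch to the flask gives the target loss constant 0.319 /d. Then 11.1 substrate turnovers fit into one of target, and a rise at 3.52 /d against a fall at 0.319 /d tops at the logarithm of that count over the difference of the two constants, which is 0.750 d. We commit to that time, with a height near the larch reading of 20.4%.

The forecast, holding that “The late decay follows second nucleophile”, puts 22.5% at 0.85 d, later than our time, and the window from 0.55 d to 1.3 d.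

The flask gives 20.8% at 0.906 d, with the window from 0.551 d to 1.45 d; our time stands 0.156 d early.

    substrate → intermediate (k = 0.147 /h)
    first nucleophile + intermediate → target (k = 2550 /M/h)
    second nucleophile + intermediate → other capture product (k = 2200 /M/h)
    intermediate → solvolysis product (k = 13.0 /h)
    substrate + target ⇌ idle adduct, settled at all times (K = 1200 /M)
    substrate + target → side product (k = 0.817 /M/h)
    second nucleophile + target → over-reaction product (k = 1.48 /M/h)

In the flask, half of the making of intermediate up to 15 d was done by 0.222 d, while free target at 0.222 d had a half-life of 1.2 d by over-reaction, 5.31 times as long. Our 0.319 /d corresponds to a half-life of 2.17 d, longer than that early figure.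

The neighbour charged with 5.0 mM of substrate, at the same equivalents, scales to 0.0796 /d, which counts 1.19 turnovers in 15 d, so from its best of 16.0% we reckon 4.87% at the end. The computed amount is 3.47%.

The runs were generated by integration from invented constants; scatter was added.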